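The numbers in the tables are simulated for substances that don't exist.

The vessel is closed, stirred and isothermal: gas is held over a racemate with single-handed free catalyst, and east is this same flask, followed to 12.0 h.

| flask | left-handed substrate | right-handed substrate | gas | free catalyst | remark | time |
|---|---|---|---|---|---|---|
| east | 0.75 M | 0.75 M | 120 mM (held) | 19 mM | the very flask that is asked about, followed so far |  |
| flask | 0.75 M | 0.75 M | 120 mM (held) | 19 mM |  | 30 h |

east run (percent of the left-handed substrate and right-handed substrate together charged)

| time / h | left-handed substrate / % | left-handed product / % |
|---|---|---|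
| 1.00 | 14.6 | 33.8 |
| 2.00 | 4.3 | 46.4 |
| 3.00 | 1.0 | 48.1 |
| 6.00 | 1.1 | 49.2 |
| 12.0 | 1.4 | 49.6 |

(readings scatter by 1 percentage point)

- free catalyst is single-handed; left-handed substrate and right-handed substrate are mirror images of each other, charged as a racemate, each of them at the stated concentration
- at the start none of the gas is in solution

- part of the left-handed substrate and right-handed substrate together gone at 30 h
- the left-handed product standing at 30 h, as a percentage of the left-handed substrate and right-handed substrate together charged

Read the rate first. In east, c(left-handed substrate) starts at half of the charged total and falls with a pseudo-first-order constant of 1.23 h⁻¹ in the first hour and 1.22 h⁻¹ in the second. So far the rate slows with the substrate while the constant holds.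

From 3.00 h the substrate readings stay near 1.17 %. The product gain up to 12.0 h then gives a rough late constant of 0.143 h⁻¹, a factor of 8.60 below the start.

Carry the tally, the logarithm of starting share over share left, which is the rate constant summed over time. Its east reading stalls at 3.76, worth 3.05 h of work at the starting constant. My own reckoning is a product of 48.8 %, and a conversion of that plus whatever right-handed substrate goes, which east does not show.

The forecast gives 50 % and 49.8 %, and it reads the floor differently from my fading constant: it “looks like a reversible step”.

    free catalyst + left-handed substrate ⇌ catalyst intermediate A (K = 3.50 M⁻¹, k = 1.30 M⁻¹ s⁻¹)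
    free catalyst + right-handed substrate ⇌ catalyst intermediate B (K = 0.850 M⁻¹, k = 0.220 M⁻¹ s⁻¹)
    reagent + catalyst intermediate A → free catalyst + left-handed product (k = 0.210 M⁻¹ s⁻¹)
    reagent + catalyst intermediate B → free catalyst + right-handed product (k = 0.0150 M⁻¹ s⁻¹)
    gas ⇌ reagent, rate k5*(csat - [reagent]) (kL = 0.00440 s⁻¹)
    free catalyst → spent catalyst (k = 2.40 × 10⁻⁴ s⁻¹)

The flask gives 54.9 % conversion and 49.8 % left-handed product, and at 30.0 h spent catalyst stands at >99.9 % of the catalyst charged. Now take the neighbour flask with a quarter of the free catalyst, and let the tally shrink with the charge. That leaves 19.7 % of left-handed substrate, and that flask holds 11.0 %.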